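## Retrosynthetic overview

1. Germacrane numbering is used. Ring A is the 3(2H)-furanone O–C10–C1(=O)–C2H=C3, ring B the ten-membered carbocycle C1–C10, ring C the α-methylene-γ-lactone C6–C7–C11–C12–O. The last bond made is the C8–O angelate (step 20).
2. Ring B is opened at C7–C8: an intramolecular chromium Barbier allylation of a 3-(bromomethyl)butenolide onto a C8 aldehyde sets C7 and C8 and turns the butenolide into ring C.
3. Ring A is opened at C1–C2 and O–C3 in one [3+2] annulation. The partners are α-hydroxy thioester 5 (C1, C8–C10, C14; C10 from (R)-citramalic acid) and terminal enyne butenolide 21 (C2–C7, C11–C13, C15).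
4. Enabling feature: ring A is the cycloisomer of an α′-hydroxy ynone. C1 is an acyl carbon next to the oxygen-bearing quaternary C10, C2=C3 is at the alkyne oxidation level with C3 as its β-carbon, and the C10 oxygen lies 5-endo to C3.
5. Order of ring formation: butenolide (step 11), then ring A (step 15), then rings B and C together (step 19). The C4=C5 geometry comes from hydroxyl-directed hydroalumination–iodination and C6 from a catalytic asymmetric alkynylation.

Key step: step 15

Remark: the C4=C5 geometry (C6 cis to C3) is the same from 9 to 31; its descriptor changes (Z in 9, E in 11–22, Z in 23–31) only because the CIP priorities change.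

Assumption: (S,S)-ProPhenol is taken to be the ligand enantiomer that directs the alkyne to the Si face of enal 12 (4R in 15); if the sense is the opposite, (R,R)-ProPhenol is used with no other change.

## Route

Step 1
Reactants: 1 (R)-citramalic acid
Product: 2 2-[(4R)-2,2,4-trimethyl-5-oxo-1,3-dioxolan-4-yl]acetic acid
Conditions: Me2C(OMe)2, TsOH·H2O (cat.), rt
Reagents that add atoms: 2,2-dimethoxypropane, COC(C)(C)OC
Why: Acid-catalysed acetalization ties the tertiary hydroxyl and the adjacent carboxyl into the five-membered dioxolanone (favoured over the six-membered alternative), which tells the C1 carboxyl from the C8 carboxyl and leaves the chiral-pool stereocenter C10 untouched.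

Step 2
Reactants: 2 dioxolanone acid
Product: 3 (5R)-5-(2-hydroxyethyl)-2,2,5-trimethyl-1,3-dioxolan-4-one
Conditions: BH3·SMe2, THF, 0 °C to rt; pH 7 aqueous work-up
Reagents that add atoms: none
Why: Chemoselective borane reduction of the free carboxylic acid in the presence of the dioxolanone ester, with a neutral work-up so that the new primary alcohol does not translactonize.

Step 3
Reactants: 3 dioxolanone alcohol
Product: 4 (5R)-5-{2-[(tert-butyldimethylsilyl)oxy]ethyl}-2,2,5-trimethyl-1,3-dioxolan-4-one
Conditions: TBSCl, imidazole, CH2Cl2, 0 °C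
Reagents that add atoms: tert-butyldimethylsilyl chloride, CC(C)(C)[Si](C)(C)Cl
Why: Standard silylation of the primary alcohol, which also removes the hydroxyl that could open the dioxolanone to a butyrolactone.

Step 4
Reactants: 4 silyl ether dioxolanone
Product: 5 S-ethyl (2R)-4-[(tert-butyldimethylsilyl)oxy]-2-hydroxy-2-methylbutanethioate
Conditions: AlMe3, EtSH, CH2Cl2, 0 °C to rt
Reagents that add atoms: ethanethiol, CCS
Why: Ester-to-thioester exchange with Me2AlSEt formed in the flask: the thiolate opens the activated dioxolanone at the acyl carbon and the aluminum hemiketal loses acetone, which unveils the tertiary hydroxyl; C10 is quaternary and cannot epimerize.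

Step 5
Reactants: 6 but-2-yne-1,4-diol
Product: 7 4-[(4-methoxybenzyl)oxy]but-2-yn-1-ol
Conditions: NaH, THF/DMF, 0 °C; 4-MeOC6H4CH2Cl, Bu4NI (cat.), rt (6 in excess)
Reagents that add atoms: 4-methoxybenzyl chloride, COc1ccc(CCl)cc1
Why: Williamson monoetherification, in which the excess of the symmetrical diol suppresses the bis-ether.

Step 6
Reactants: 7 mono-PMB butynediol
Product: 9 (2Z)-3-iodo-4-[(4-methoxybenzyl)oxy]but-2-en-1-ol, via cyclic alkenylaluminate 8 (not isolated)
Conditions: NaAlH2(OCH2CH2OMe)2, THF, 0 °C; then I2, THF, −78 °C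
Reagents that add atoms: iodine, II
Why: Hydroxyl-directed trans-hydroalumination of a propargylic alcohol (hydride to the carbon next to the carbinol, aluminum on the distal carbon in the five-membered alkoxyaluminate) followed by iodinolysis with retention should give only the Z-iodoalkene, which fixes the C4=C5 geometry of the target.

Step 7
Reactants: 9 Z-iodoalkenol; 10 ethynyltrimethylsilane
Product: 11 (2E)-4-[(4-methoxybenzyl)oxy]-3-[(trimethylsilyl)ethynyl]but-2-en-1-ol
Conditions: Pd(PPh3)2Cl2 (cat.), CuI (cat.), Et3N, THF, rt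
Reagents that add atoms: none
Why: Sonogashira coupling of an alkenyl iodide proceeds with retention of alkene geometry and tolerates the free allylic alcohol.

Step 8
Reactants: 11 enyne alcohol
Product: 12 (2E)-4-[(4-methoxybenzyl)oxy]-3-[(trimethylsilyl)ethynyl]but-2-enal
Conditions: MnO2, CH2Cl2, rt
Reagents that add atoms: none
Why: Chemoselective allylic oxidation with MnO2 under neutral conditions; the formyl group is trans to the CH2OPMB arm, so no cyclic hemiacetal can form and the geometry should hold.

Step 9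
Reactants: 12 enal; 13 tert-butyldimethyl(prop-2-yn-1-yloxy)silane
Product: 15 (4R,5E)-1-[(tert-butyldimethylsilyl)oxy]-6-{[(4-methoxybenzyl)oxy]methyl}-8-(trimethylsilyl)octa-5-en-2,7-diyn-4-ol, via methylzinc acetylide 14 (not isolated)
Conditions: (S,S)-ProPhenol (20 mol %), Me2Zn, Ph3P=O (40 mol %), toluene, 0 °C
Reagents that add atoms: none
Why: Catalytic enantioselective alkynylation of an α,β-unsaturated aldehyde by a dinuclear zinc–ProPhenol catalyst, a substrate class on which this reaction is reliable; the ligand directs the zinc acetylide to the Si face and so sets C6 (4R in 15).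

Step 10
Reactants: 15 (4R)-enediynol
Product: 17 (2Z,4R,5E)-1-[(tert-butyldimethylsilyl)oxy]-2-iodo-6-{[(4-methoxybenzyl)oxy]methyl}-8-(trimethylsilyl)octa-2,5-dien-7-yn-4-ol, via cyclic alkenylaluminate 16 (not isolated)
Conditions: NaAlH2(OCH2CH2OMe)2, THF, −20 to 0 °C; then I2, THF, −78 °C
Reagents that add atoms: iodine, II
Why: The same hydroxyl-directed trans-hydroalumination–iodination as in step 6, now on the secondary propargylic alcohol: hydride goes to C7 and iodine to C11 cis to C6, the geometry needed for lactonization, while the non-propargylic silyl enyne should stay untouched at low temperature and C6 is not affected.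

Step 11
Reactants: 17 Z-iodo dienynol
Product: 18 (5R)-3-{[(tert-butyldimethylsilyl)oxy]methyl}-5-[(1E)-2-{[(4-methoxybenzyl)oxy]methyl}-4-(trimethylsilyl)but-1-en-3-yn-1-yl]furan-2(5H)-one
Conditions: Pd(PPh3)4 (5 mol %), CO (1 atm), K2CO3, THF, 40 °C
Reagents that add atoms: carbon monoxide, [C-]#[O+]
Why: Carbonylative lactonization of a (Z)-γ-hydroxy alkenyl iodide (oxidative addition, CO insertion, capture of the acylpalladium by the cis-disposed C6 hydroxyl) gives the butenolide with C12 from CO; C6 keeps its configuration because only its O–H bond reacts.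

Step 12
Reactants: 18 PMB-protected butenolide
Product: 19 (5R)-3-{[(tert-butyldimethylsilyl)oxy]methyl}-5-[(1E)-2-(hydroxymethyl)-4-(trimethylsilyl)but-1-en-3-yn-1-yl]furan-2(5H)-one
Conditions: DDQ, CH2Cl2/pH 7 buffer, 0 °C
Reagents that add atoms: none
Why: Oxidative cleavage of the electron-rich PMB ether by DDQ leaves the silyl groups, the butenolide and the enyne intact.

Step 13
Reactants: 19 C15 alcohol
Product: 20 (5R)-5-[(1E)-2-(acetoxymethyl)-4-(trimethylsilyl)but-1-en-3-yn-1-yl]-3-{[(tert-butyldimethylsilyl)oxy]methyl}furan-2(5H)-one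
Conditions: Ac2O, pyridine, DMAP (cat.), CH2Cl2, 0 °C
Reagents that add atoms: acetic anhydride, CC(=O)OC(C)=O
Why: Acetylation of the only free hydroxyl installs the C15 acetate of the target under conditions too mild to deprotonate C6.

Step 14
Reactants: 20 bis-silylated acetate
Product: 21 (5R)-5-[(1E)-2-(acetoxymethyl)but-1-en-3-yn-1-yl]-3-(hydroxymethyl)furan-2(5H)-one
Conditions: Bu4NF, AcOH (1:1), THF, 0 °C to rt
Reagents that add atoms: none
Why: Fluoride-mediated desilylation removes the alkynyl trimethylsilyl group and the primary silyl ether in one operation, and the AcOH buffer keeps the medium non-basic so that the acetate and the C6–H of the butenolide should survive.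

Step 15
Reactants: 5 α-hydroxy thioester; 21 terminal enyne butenolide
Product: 23 [(2Z)-3-[(2R)-4-(hydroxymethyl)-5-oxo-2,5-dihydrofuran-2-yl]-2-[(5R)-5-{2-[(tert-butyldimethylsilyl)oxy]ethyl}-5-methyl-4-oxo-4,5-dihydrofuran-2-yl]prop-2-en-1-yl] acetate, via hydroxy ynone 22 (not isolated)
Conditions: PdCl2(dppf) (10 mol %), P(2-furyl)3 (25 mol %), CuI (1.7 equiv), Et3N (3 equiv), DMF, rt to 40 °C
Reagents that add atoms: none
Why: Proposed new method: zerovalent palladium inserts into the acyl–sulfur bond of 5 (CuI assists and binds the thiolate as CuSEt), the copper acetylide of 21 transmetalates and reductive elimination forms C1–C2, giving the α′-hydroxy ynone 22; its tertiary hydroxyl then adds to the copper- and amine-activated, ketone-polarized triple bond at C3, and protonation at C2 gives the vinylogous ester 23. The closest known reactions are the palladium/copper coupling of thioesters with terminal alkynes to ynones and the separate base- or π-acid-mediated cycloisomerization of α′-hydroxy ynones to 3(2H)-furanones; what is new is their merger into a single [3+2] annulation on a free α-hydroxy thioester. Ring A is closed in the 5-endo-dig mode (O–C3), the only closure open to the C10 oxygen, while C1–C2 is formed between the two fragments. No stereocenter is created: C10 is quaternary and carried over from 1, and C6 and the C4=C5 geometry of 21 are not part of any intermediate. The step needs chemoselectivity for the thioester over the lactone, the acetate and the primary hydroxyl, which the soft copper-assisted C–S activation secures, and regioselectivity for O-attack at C3, which the conjugation of C2≡C3 with the C1 ketone secures. It also needs C6–H and the allylic acetate to outlast the amine and the palladium, for which the low temperature, the limited Et3N and the copper-driven turnover are relied on.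

Step 16
Reactants: 23 furanone–butenolide alcohol
Product: 24 [(2Z)-3-[(2R)-4-(bromomethyl)-5-oxo-2,5-dihydrofuran-2-yl]-2-[(5R)-5-{2-[(tert-butyldimethylsilyl)oxy]ethyl}-5-methyl-4-oxo-4,5-dihydrofuran-2-yl]prop-2-en-1-yl] acetate
Conditions: CBr4, PPh3, CH2Cl2, 0 °C
Reagents that add atoms: carbon tetrabromide, BrC(Br)(Br)Br
Why: Appel bromination of the only free hydroxyl (primary, allylic) under neutral conditions gives the allylic bromide by direct displacement, with the silyl ether, the acetate and both unsaturated rings inert.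

Step 17
Reactants: 24 allylic bromide silyl ether
Product: 25 [(2Z)-3-[(2R)-4-(bromomethyl)-5-oxo-2,5-dihydrofuran-2-yl]-2-[(5R)-5-(2-hydroxyethyl)-5-methyl-4-oxo-4,5-dihydrofuran-2-yl]prop-2-en-1-yl] acetate
Conditions: HF (48% aq.), MeCN, 0 °C
Reagents that add atoms: none
Why: Acidic cleavage of the primary silyl ether, chosen over basic fluoride because the allylic bromide and the acetate tolerate acid.

Step 18
Reactants: 25 primary alcohol
Product: 26 [(2Z)-3-[(2R)-4-(bromomethyl)-5-oxo-2,5-dihydrofuran-2-yl]-2-[(5R)-5-methyl-4-oxo-5-(2-oxoethyl)-4,5-dihydrofuran-2-yl]prop-2-en-1-yl] acetate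
Conditions: Dess–Martin periodinane, CH2Cl2, 0 °C to rt (no base)
Reagents that add atoms: none
Why: Dess–Martin oxidation gives the aldehyde under slightly acidic conditions, which avoids E1cB opening of ring A through loss of the β-oxygen and leaves the allylic bromide alone; 26 is used at once.

Step 19
Reactants: 26 seco bromo aldehyde
Product: 28 (4Z,6R,7R,8S,10R)-15-acetoxy-8-hydroxy-1-oxo-3,10-epoxygermacra-2,4,11(13)-trien-12,6-olide, via allylchromium 27 (not isolated)
Conditions: CrCl2 (6 equiv), DMF, rt, slow addition of 26 (high dilution)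
Reagents that add atoms: none
Why: Intramolecular Nozaki–Hiyama (chromium Barbier) allylation, a ring closure with precedent for ten-membered germacranolide rings: the allylchromium adds through its γ-carbon C7 in a six-membered Zimmerman–Traxler chair, which closes ring B at C7–C8 and shifts the double bond to the exocyclic C11=C13 of ring C; C7 is set by attack on the butenolide face opposite to the C5 substituent at C6 (trans-lactone), and C8 by the ring-locked E geometry of the γ-substituent with the aldehyde residue equatorial (C8–O anti to C6, 8S).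

Step 20
Reactants: 28 macrocyclic alcohol; 29 angelic acid
Product: 31 (4Z,6R,7R,8S,10R)-15-acetoxy-8-[(2Z)-2-methylbut-2-enoyloxy]-1-oxo-3,10-epoxygermacra-2,4,11(13)-trien-12,6-olide (target CNP0122132.1), via mixed anhydride 30 (not isolated)
Conditions: 2,4,6-Cl3C6H2COCl, Et3N, toluene, rt; then 28, toluene, 80 °C
Reagents that add atoms: none
Why: Yamaguchi-type esterification through the mixed anhydride without a nucleophilic catalyst, conditions known to acylate hindered secondary alcohols with angelic acid without Z-to-E isomerization; the C8–O bond is not broken, so the configuration is retained.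

## Compound list

1 | (R)-citramalic acid, (2R)-2-hydroxy-2-methylbutanedioic acid | C[C@@](O)(CC(=O)O)C(=O)O | starting material
2 | 2-[(4R)-2,2,4-trimethyl-5-oxo-1,3-dioxolan-4-yl]acetic acid | C[C@]1(CC(=O)O)OC(C)(C)OC1=O | intermediate
3 | (5R)-5-(2-hydroxyethyl)-2,2,5-trimethyl-1,3-dioxolan-4-one | C[C@]1(CCO)OC(C)(C)OC1=O | intermediate
4 | (5R)-5-{2-[(tert-butyldimethylsilyl)oxy]ethyl}-2,2,5-trimethyl-1,3-dioxolan-4-one | C[C@]1(CCO[Si](C)(C)C(C)(C)C)OC(C)(C)OC1=O | intermediate
5 | S-ethyl (2R)-4-[(tert-butyldimethylsilyl)oxy]-2-hydroxy-2-methylbutanethioate | CCSC(=O)[C@](C)(O)CCO[Si](C)(C)C(C)(C)C | intermediate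
6 | but-2-yne-1,4-diol | OCC#CCO | starting material
7 | 4-[(4-methoxybenzyl)oxy]but-2-yn-1-ol | OCC#CCOCc1ccc(OC)cc1 | intermediate
8 | cyclic sodium alkenylaluminate from 7 (five-membered ring O–CH2–CH=C(CH2OPMB)–Al, two 2-methoxyethoxy groups on Al) | [Na+].COCCO[Al-]1(OCCOC)OCC=C1COCc1ccc(OC)cc1 | intermediate (not isolated)
9 | (2Z)-3-iodo-4-[(4-methoxybenzyl)oxy]but-2-en-1-ol | OC/C=C(\I)COCc1ccc(OC)cc1 | intermediate
10 | ethynyltrimethylsilane | C#C[Si](C)(C)C | starting material
11 | (2E)-4-[(4-methoxybenzyl)oxy]-3-[(trimethylsilyl)ethynyl]but-2-en-1-ol | OC/C=C(/COCc1ccc(OC)cc1)C#C[Si](C)(C)C | intermediate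
12 | (2E)-4-[(4-methoxybenzyl)oxy]-3-[(trimethylsilyl)ethynyl]but-2-enal | O=C/C=C(/COCc1ccc(OC)cc1)C#C[Si](C)(C)C | intermediate
13 | tert-butyldimethyl(prop-2-yn-1-yloxy)silane | C#CCO[Si](C)(C)C(C)(C)C | starting material
14 | methyl{3-[(tert-butyldimethylsilyl)oxy]prop-1-yn-1-yl}zinc | C[Zn]C#CCO[Si](C)(C)C(C)(C)C | intermediate (not isolated)
15 | (4R,5E)-1-[(tert-butyldimethylsilyl)oxy]-6-{[(4-methoxybenzyl)oxy]methyl}-8-(trimethylsilyl)octa-5-en-2,7-diyn-4-ol | O[C@@H](C#CCO[Si](C)(C)C(C)(C)C)/C=C(/COCc1ccc(OC)cc1)C#C[Si](C)(C)C | intermediate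
16 | cyclic sodium alkenylaluminate from 15 (five-membered ring O–C6H–C7H=C11(CH2OTBS)–Al, two 2-methoxyethoxy groups on Al) | [Na+].COCCO[Al-]1(OCCOC)O[C@H](/C=C(/COCc2ccc(OC)cc2)C#C[Si](C)(C)C)C=C1CO[Si](C)(C)C(C)(C)C | intermediate (not isolated)
17 | (2Z,4R,5E)-1-[(tert-butyldimethylsilyl)oxy]-2-iodo-6-{[(4-methoxybenzyl)oxy]methyl}-8-(trimethylsilyl)octa-2,5-dien-7-yn-4-ol | O[C@@H](/C=C(\I)CO[Si](C)(C)C(C)(C)C)/C=C(/COCc1ccc(OC)cc1)C#C[Si](C)(C)C | intermediate
18 | (5R)-3-{[(tert-butyldimethylsilyl)oxy]methyl}-5-[(1E)-2-{[(4-methoxybenzyl)oxy]methyl}-4-(trimethylsilyl)but-1-en-3-yn-1-yl]furan-2(5H)-one | C[Si](C)(C)C#C\C(COCc1ccc(OC)cc1)=C/[C@H]1OC(=O)C(CO[Si](C)(C)C(C)(C)C)=C1 | intermediate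
19 | (5R)-3-{[(tert-butyldimethylsilyl)oxy]methyl}-5-[(1E)-2-(hydroxymethyl)-4-(trimethylsilyl)but-1-en-3-yn-1-yl]furan-2(5H)-one | C[Si](C)(C)C#C\C(CO)=C/[C@H]1OC(=O)C(CO[Si](C)(C)C(C)(C)C)=C1 | intermediate
20 | (5R)-5-[(1E)-2-(acetoxymethyl)-4-(trimethylsilyl)but-1-en-3-yn-1-yl]-3-{[(tert-butyldimethylsilyl)oxy]methyl}furan-2(5H)-one | C[Si](C)(C)C#C\C(COC(C)=O)=C/[C@H]1OC(=O)C(CO[Si](C)(C)C(C)(C)C)=C1 | intermediate
21 | (5R)-5-[(1E)-2-(acetoxymethyl)but-1-en-3-yn-1-yl]-3-(hydroxymethyl)furan-2(5H)-one | C#C\C(COC(C)=O)=C/[C@H]1OC(=O)C(CO)=C1 | intermediate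
22 | (5R)-5-[(1E,6R)-2-(acetoxymethyl)-8-[(tert-butyldimethylsilyl)oxy]-6-hydroxy-6-methyl-5-oxooct-1-en-3-yn-1-yl]-3-(hydroxymethyl)furan-2(5H)-one | CC(=O)OC/C(=C/[C@H]1OC(=O)C(CO)=C1)C#CC(=O)[C@](C)(O)CCO[Si](C)(C)C(C)(C)C | intermediate (not isolated)
23 | [(2Z)-3-[(2R)-4-(hydroxymethyl)-5-oxo-2,5-dihydrofuran-2-yl]-2-[(5R)-5-{2-[(tert-butyldimethylsilyl)oxy]ethyl}-5-methyl-4-oxo-4,5-dihydrofuran-2-yl]prop-2-en-1-yl] acetate | CC(=O)OC/C(=C/[C@H]1OC(=O)C(CO)=C1)C1=CC(=O)[C@@](C)(CCO[Si](C)(C)C(C)(C)C)O1 | intermediate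
24 | [(2Z)-3-[(2R)-4-(bromomethyl)-5-oxo-2,5-dihydrofuran-2-yl]-2-[(5R)-5-{2-[(tert-butyldimethylsilyl)oxy]ethyl}-5-methyl-4-oxo-4,5-dihydrofuran-2-yl]prop-2-en-1-yl] acetate | CC(=O)OC/C(=C/[C@H]1OC(=O)C(CBr)=C1)C1=CC(=O)[C@@](C)(CCO[Si](C)(C)C(C)(C)C)O1 | intermediate
25 | [(2Z)-3-[(2R)-4-(bromomethyl)-5-oxo-2,5-dihydrofuran-2-yl]-2-[(5R)-5-(2-hydroxyethyl)-5-methyl-4-oxo-4,5-dihydrofuran-2-yl]prop-2-en-1-yl] acetate | CC(=O)OC/C(=C/[C@H]1OC(=O)C(CBr)=C1)C1=CC(=O)[C@@](C)(CCO)O1 | intermediate
26 | [(2Z)-3-[(2R)-4-(bromomethyl)-5-oxo-2,5-dihydrofuran-2-yl]-2-[(5R)-5-methyl-4-oxo-5-(2-oxoethyl)-4,5-dihydrofuran-2-yl]prop-2-en-1-yl] acetate | CC(=O)OC/C(=C/[C@H]1OC(=O)C(CBr)=C1)C1=CC(=O)[C@@](C)(CC=O)O1 | intermediate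
27 | allylchromium dichloride from 26 (CrCl2 group on C13 in place of bromine) | CC(=O)OC/C(=C/[C@H]1OC(=O)C(C[Cr](Cl)Cl)=C1)C1=CC(=O)[C@@](C)(CC=O)O1 | intermediate (not isolated)
28 | (4Z,6R,7R,8S,10R)-15-acetoxy-8-hydroxy-1-oxo-3,10-epoxygermacra-2,4,11(13)-trien-12,6-olide | C=C1C(=O)O[C@@H]2/C=C(/COC(C)=O)C3=CC(=O)[C@@](C)(C[C@H](O)[C@@H]12)O3 | intermediate
29 | angelic acid, (2Z)-2-methylbut-2-enoic acid | C/C=C(/C)C(=O)O | starting material
30 | angelic 2,4,6-trichlorobenzoic anhydride | C/C=C(/C)C(=O)OC(=O)c1c(Cl)cc(Cl)cc1Cl | intermediate (not isolated)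
31 | (4Z,6R,7R,8S,10R)-15-acetoxy-8-[(2Z)-2-methylbut-2-enoyloxy]-1-oxo-3,10-epoxygermacra-2,4,11(13)-trien-12,6-olide (CNP0122132.1) | C=C1C(=O)O[C@@H]2/C=C(/COC(C)=O)C3=CC(=O)[C@@](C)(C[C@H](OC(=O)/C(C)=C\C)[C@@H]12)O3 | target

## Step count and risks

Total step count: 20. Longest linear sequence: 16 steps (steps 5–20, from but-2-yne-1,4-diol); the thioester branch (steps 1–4) joins at step 15.

Steps most likely to fail:

**Step 15 (proposed new method).** The oxa-Michael closure may lag behind the coupling, so that 22 stays in the amine/copper thiolate medium and is lost to thiolate addition. The free α-hydroxyl may also slow transmetalation, so that decarbonylation of the hindered acylpalladium competes. Prolonged exposure to amine and palladium may further erode C6 or ionize the allylic acetate. The fallback uses known reactions only, in two stages, and sets out from 5. Silylation (Me3SiCl, imidazole, CH2Cl2) should give S-ethyl (2R)-4-[(tert-butyldimethylsilyl)oxy]-2-methyl-2-[(trimethylsilyl)oxy]butanethioate F1. The palladium/copper thioester–alkyne coupling is then run with 21 as a plain ynone synthesis and should give the silyloxy ynone F2, which can neither cyclize nor chelate. Citric acid in MeOH releases 22, which is now isolated, and (Ph3P)AuNTf2 (monovalent gold, toluene, rt) effects the known 5-endo-dig cycloisomerization. The route is rejoined at 23.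

**Step 19.** Ring strain may slow the cyclization so that the allylchromium is protonated or couples between molecules. The tether through ring A may also force the aldehyde through a transition state other than the chair with the C9 residue equatorial, giving poor facial selectivity at the aldehyde and the wrong configuration at C8. The fallback sets C8 by inversion instead of by the ring closure and sets out from 26. If the cyclization delivers the C8 epimer, (4Z,6R,7R,8R,10R)-15-acetoxy-8-hydroxy-1-oxo-3,10-epoxygermacra-2,4,11(13)-trien-12,6-olide F3, this is esterified under Mitsunobu conditions with 29 (PPh3, diisopropyl azodicarboxylate, toluene, 0 °C). Inversion at C8 gives the angelate directly, replacing step 20. The route is rejoined at 31.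

**Step 10.** Hydride delivery may not stay at the propargylic triple bond: the same alkoxyaluminate can reduce the conjugated enyne, or the alkenylaluminate can expel the neighbouring silyloxy group to give an allene. The fallback avoids aluminum hydride and sets out from 15. Hydroxyl-directed ruthenium-catalysed trans-hydrosilylation ([Cp*Ru(MeCN)3]PF6, Et3SiH, CH2Cl2, 0 °C) should place silicon on the distal alkyne carbon C11 and give (2Z,4R,5E)-1-[(tert-butyldimethylsilyl)oxy]-6-{[(4-methoxybenzyl)oxy]methyl}-2-(triethylsilyl)-8-(trimethylsilyl)octa-2,5-dien-7-yn-4-ol F4. Iododesilylation with N-iodosuccinimide in (CF3)2CHOH, with retention, then gives the iodide. The route is rejoined at 17.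

## Further compounds

F1 | step 15 | S-ethyl (2R)-4-[(tert-butyldimethylsilyl)oxy]-2-methyl-2-[(trimethylsilyl)oxy]butanethioate | CCSC(=O)[C@](C)(O[Si](C)(C)C)CCO[Si](C)(C)C(C)(C)C
F2 | step 15 | (5R)-5-[(1E,6R)-2-(acetoxymethyl)-8-[(tert-butyldimethylsilyl)oxy]-6-methyl-5-oxo-6-[(trimethylsilyl)oxy]oct-1-en-3-yn-1-yl]-3-(hydroxymethyl)furan-2(5H)-one | CC(=O)OC/C(=C/[C@H]1OC(=O)C(CO)=C1)C#CC(=O)[C@](C)(O[Si](C)(C)C)CCO[Si](C)(C)C(C)(C)C
F3 | step 19 | (4Z,6R,7R,8R,10R)-15-acetoxy-8-hydroxy-1-oxo-3,10-epoxygermacra-2,4,11(13)-trien-12,6-olide | C=C1C(=O)O[C@@H]2/C=C(/COC(C)=O)C3=CC(=O)[C@@](C)(C[C@@H](O)[C@@H]12)O3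
F4 | step 10 | (2Z,4R,5E)-1-[(tert-butyldimethylsilyl)oxy]-6-{[(4-methoxybenzyl)oxy]methyl}-2-(triethylsilyl)-8-(trimethylsilyl)octa-2,5-dien-7-yn-4-ol | O[C@@H](/C=C(\[Si](CC)(CC)CC)CO[Si](C)(C)C(C)(C)C)/C=C(/COCc1ccc(OC)cc1)C#C[Si](C)(C)C
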